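The arene is built by a Dötz benzannulation. The feature exploited is the pentasubstituted benzene ring with para oxygens at C3′ and C6′, of which only C6′–O (between C1′ and the formyl-bearing C5′) is sulfated. The carbene carbon becomes C3′ (ether) and CO becomes C6′ (the only free phenol). Bonds C2′–C3′, C1′–C6′ and C5′–C6′ close the ring in one operation with all five substituents in place. The precursors are a sclareolide-derived (11S)-11-ethynyl-11-silyloxydrim-8-ene and an α-alkoxy alkenyl chromium carbene carrying the formyl carbon as an acetal. A later allylic diazene transposition relays C11 chirality into the 8β-methyl centre and the E C9=C11 alkene.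

Key step: step 12

Remark (assumption): the target is drawn as the free aryl hydrogen sulfate; the last step is written to deliver this acid form, and the ammonium salt 30 is the form in which the sulfate is carried and stored.
Remark (descriptors): a drim-8-ene has no stereocentre at C8, so alkyne 13 is a plain (5S,10S)-drim-8-ene and the 8-epi (8β-methyl, 8S) centre first arises in step 15. In the carbene complex the ether oxygen on C2 outranks the carbene carbon, so the isomer with the acetal carbon trans to the carbene carbon is (Z) and the isomer with it cis is (E).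
Remark (protecting groups): methyl ethers at C3′/C4′ could not be cleaved late without destroying the aryl sulfate and the acid-labile C9=C11 alkene. Both oxygens are therefore carried as fluoride-labile 2-(trimethylsilyl)ethyl ethers, C11–O as a triethylsilyl ether, and the sulfate as its 2,2,2-trichloroethyl diester.

Step 1
Reactants: 1 (+)-sclareolide
Product: 3 11-hydroxysclareolide (C11 epimers), via potassium enolate 2 (not isolated)
Conditions: KN(SiMe3)2, THF, −78 °C; 2-(phenylsulfonyl)-3-phenyloxaziridine, −78 °C; aq. NH4Cl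
Reagents that add atoms: 2-(phenylsulfonyl)-3-phenyloxaziridine, O=S(=O)(c1ccccc1)N1OC1c1ccccc1
Why: Electrophilic α-hydroxylation of the lactone enolate (enolate oxidation) places an oxygen on C11 so that C12 can be excised, and the C11 configuration is irrelevant because this carbon becomes a carbonyl carbon in step 3.

Step 2
Reactants: 3 11-hydroxysclareolide
Product: 4 13,14,15,16-tetranorlabdane-8α,11,12-triol (C11 epimers)
Conditions: LiAlH4, THF, 0 °C → rt; aqueous NaOH work-up
Reagents that add atoms: none
Why: Hydride reduction of the lactone (ester to diol) should give the 11,12-diol beside the untouched tertiary 8α-hydroxyl.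

Step 3
Reactants: 4 13,14,15,16-tetranorlabdane-8α,11,12-triol
Product: 5 8α-hydroxydriman-11-al
Conditions: NaIO4, THF/H2O, rt
Reagents that add atoms: none
Why: Periodate glycol cleavage of the vicinal 11,12-diol removes C12 as formaldehyde and leaves the C11 aldehyde, the tertiary C8 hydroxyl having no vicinal partner.

Step 4
Reactants: 5 8α-hydroxydriman-11-al
Product: 6 (5S,10S)-drim-8-en-11-al
Conditions: p-TsOH·H2O (5 mol %), toluene, 80 °C
Reagents that add atoms: none
Why: Acid-catalysed dehydration of the aldol-type β-hydroxy aldehyde through its enol should give the conjugated tetrasubstituted enal (the bicyclic counterpart of β-cyclocitral), toward which any β,γ-unsaturated isomers equilibrate under the same conditions, the C8 and C9 centres being erased on purpose.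

Step 5
Reactants: 6 (5S,10S)-drim-8-en-11-al; 7 ethynyl(trimethyl)silane
Product: 9 11-[(trimethylsilyl)ethynyl]drim-8-en-11-ol (C11 epimers), via lithium (trimethylsilyl)acetylide 8 (not isolated)
Conditions: 7, n-BuLi, THF, −78 °C; then 6, −78 → 0 °C; aq. NH4Cl
Reagents that add atoms: none
Why: 1,2-Addition of a lithium acetylide to the aldehyde should be clean because conjugate addition is blocked at the tetrasubstituted β-carbon, and the C11 mixture is removed in the next step.

Step 6
Reactants: 9 11-[(trimethylsilyl)ethynyl]drim-8-en-11-ol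
Product: 10 11-[(trimethylsilyl)ethynyl]drim-8-en-11-one
Conditions: MnO2, CH2Cl2, rt
Reagents that add atoms: none
Why: MnO2 oxidation is selective for this doubly activated (allylic and propargylic) alcohol and should give the cross-conjugated ynone without touching the alkene.

Step 7
Reactants: 10 11-[(trimethylsilyl)ethynyl]drim-8-en-11-one
Product: 12 (11S)-11-ethynyldrim-8-en-11-ol, via (11R)-silylalkynyl carbinol 11 (not isolated)
Conditions: (R)-2-methyl-CBS-oxazaborolidine (30 mol %), BH3·SMe2, THF, −30 °C; MeOH; then K2CO3, MeOH, rt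
Reagents that add atoms: none
Why: In the CBS reduction the bulky tetrasubstituted alkenyl group acts as the large substituent and the rod-like silylalkynyl group as the small one, so the (R)-catalyst should set C11 by catalyst control, after which base-mediated methanolysis of the C–Si bond frees the terminal alkyne (the descriptor changes from 11R to 11S without any change of geometry).

Step 8
Reactants: 12 (11S)-11-ethynyldrim-8-en-11-ol
Product: 13 (11S)-11-ethynyl-11-(triethylsilyloxy)drim-8-ene
Conditions: Et3SiOTf, 2,6-lutidine, CH2Cl2, −78 → 0 °C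
Reagents that add atoms: triethylsilyl trifluoromethanesulfonate, CC[Si](CC)(CC)OS(=O)(=O)C(F)(F)F
Why: Silyl triflate silylation of the hindered secondary alcohol gives a bulky propargylic ether that survives the benzannulation and is later removed by buffered HF without harm to aryl ethers, acetal or sulfate diester.

Step 9
Reactants: 14 3,3-diethoxyprop-1-yne; 15 2-(trimethylsilyl)ethanol
Product: 16 (Z)-[2-(3,3-diethoxyprop-1-enyloxy)ethyl]trimethylsilane
Conditions: KOt-Bu (20 mol %), DMSO, 60 °C
Reagents that add atoms: none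
Why: Base-catalysed anti addition of the alkoxide to the terminal carbon of the alkyne (nucleophilic hydroalkoxylation), assisted by the inductively withdrawing propargylic acetal, should give the (Z)-β-alkoxyacrolein acetal with a fluoride-labile O-substituent at the future C4′ oxygen.

Step 10
Reactants: 16 (Z)-[2-(3,3-diethoxyprop-1-enyloxy)ethyl]trimethylsilane; 17 chromium hexacarbonyl
Product: 20 tetramethylammonium acylpentacarbonylchromate, via vinyllithium 18 (not isolated), via lithium acylchromate 19 (not isolated)
Conditions: t-BuLi, THF, −78 → −30 °C; Cr(CO)6, −78 → 0 °C; Me4NBr, H2O, 0 °C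
Reagents that add atoms: tetramethylammonium bromide, C[N+](C)(C)C.[Br-]
Why: α-Deprotonation of the enol ether (as with dihydropyran, a cyclic Z enol ether) with retention, addition of the vinyllithium to a CO ligand (Fischer carbene synthesis) and cation exchange should give the storable ammonium acylmetalate with the acetal carbon trans to the carbene carbon.

Step 11
Reactants: 20 tetramethylammonium acylpentacarbonylchromate; 15 2-(trimethylsilyl)ethanol
Product: 22 pentacarbonyl{(Z)-4,4-diethoxy-1,2-bis[2-(trimethylsilyl)ethoxy]but-2-en-1-ylidene}chromium, via acetoxycarbene complex 21 (not isolated)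
Conditions: AcBr, CH2Cl2, −40 °C; then 15, −40 → 0 °C
Reagents that add atoms: none
Why: O-Acylation of the acylmetalate and addition–elimination of the alcohol at the activated carbene carbon (acyloxy/alkoxy exchange) installs a removable ether at the future C3′ oxygen, only acetic acid being set free so that enol ether and acetal survive.

Step 12
Reactants: 13 (11S)-11-ethynyl-11-(triethylsilyloxy)drim-8-ene; 22 pentacarbonyl{(Z)-4,4-diethoxy-1,2-bis[2-(trimethylsilyl)ethoxy]but-2-en-1-ylidene}chromium
Product: 24 (11R)-11-{5′-(diethoxymethyl)-6′-hydroxy-3′,4′-bis[2-(trimethylsilyl)ethoxy]phenyl}-11-(triethylsilyloxy)drim-8-ene, via arene tricarbonylchromium complex 23 (not isolated)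
Conditions: 22 (1.5 equiv), THF (degassed), 55 °C; then air, Et2O, rt
Reagents that add atoms: none
Why: Thermal loss of one CO lets the terminal alkyne insert into the Cr=C bond (C2′–C3′), CO insertion follows (C1′–C6′), and 6π-electrocyclisation (C5′–C6′) with tautomerisation of the C5′ hydrogen gives the phenol as its Cr(CO)3 complex, which air demetallates. This is the Dötz benzannulation of an α-alkoxy alkenyl Fischer carbene with a terminal alkyne, the best-behaved substrate class for this reaction. The one new ring is closed by thermal disrotatory 6π-electrocyclic bond formation between C5′ and the CO-derived C6′, the acetal on C5′ lying trans to the carbene carbon and so outside the closing termini. No stereocentre is formed, and C11, which is insulated from the reacting π-system, is carried through unchanged (its descriptor becomes R only because aryl outranks alkenyl). The step needs regioselective insertion, secured by the steric difference between the hydrogen end of the alkyne and the end bearing the bulky C11 silyloxy-drimenyl group, which puts C1′ next to the CO-derived carbon so that the only free hydroxyl is at C6′. It also needs phenol formation to outrun cyclopentannulation and ketene trapping, which the alkenyl carbene, the donor solvent and the silyl cap on the propargylic oxygen favour.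

Step 13
Reactants: 24 Dötz phenol
Product: 25 6′-O-(2,2,2-trichloroethoxysulfonyl) derivative of 24
Conditions: Cl3CCH2OSO2Cl, Et3N, DMAP, THF, 0 °C → rt
Reagents that add atoms: 2,2,2-trichloroethyl chlorosulfate, ClS(=O)(=O)OCC(Cl)(Cl)Cl
Why: Sulfonylation of the only free phenol with the chlorosulfate (DMAP catalysis) gives a neutral sulfate diester and removes the ortho phenol that could otherwise form a quinone methide when C11 is activated.

Step 14
Reactants: 25 trichloroethyl sulfate silyl ether
Product: 26 (11R)-C11 alcohol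
Conditions: HF·pyridine, pyridine, THF, 0 °C → rt
Reagents that add atoms: none
Why: Pyridine-buffered HF cleaves the triethylsilyl ether (fluoride-mediated Si–O cleavage) while the aryl silylethyl ethers, the acetal and the sulfate diester should be stable.

Step 15
Reactants: 26 (11R)-C11 alcohol
Product: 29 (E)-11-aryl-8-epi-drim-9(11)-ene trichloroethyl sulfate (8β-methyl, 8S), via hydrazone adduct 27 (not isolated), via allylic diazene 28 (not isolated)
Conditions: N-isopropylidene-N′-(2-nitrobenzenesulfonyl)hydrazine, PPh3, DEAD, THF, 0 → 23 °C; then CF3CH2OH/H2O, 23 °C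
Reagents that add atoms: none
Why: Mitsunobu displacement by the sulfonyl hydrazone inverts C11, hydrazone hydrolysis and sulfinate loss unmask the monoalkyl diazene, and its retro-ene loss of N2 (allylic diazene rearrangement, reductive 1,3-transposition) delivers hydrogen suprafacially to C8 from the α face, anti to the C10 methyl, with the aryl group turned toward C8, so that the C11 configuration from step 7 is relayed into the 8β-methyl (8S) centre and the E alkene.

Step 16
Reactants: 29 (E)-alkene trichloroethyl sulfate
Product: 30 ammonium aryl sulfate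
Conditions: Zn dust, HCO2NH4, MeOH, rt
Reagents that add atoms: ammonium formate, [NH4+].[O-]C=O
Why: Reductive β-elimination of the trichloroethyl group by Zn (loss of 1,1-dichloroethene) frees the sulfate monoester under neutral conditions that should leave alkene, acetal and silylethyl ethers untouched.

Step 17
Reactants: 30 ammonium aryl sulfate
Product: 32 CNP0149861.1 (target, free hydrogen sulfate), via catechol acetal salt 31 (not isolated)
Conditions: n-Bu4NF, DMF, 60 °C (argon); then 0.5 M HCl to pH 2, 0 °C; C18 chromatography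
Reagents that add atoms: water, O
Why: Fluoride attack at silicon triggers β-fragmentation of both aryl 2-(trimethylsilyl)ethyl ethers (loss of ethene) under basic conditions that spare the alkene and the sulfate monoester, and brief cold acidification hydrolyses the electron-rich benzylic acetal and protonates the sulfate.

Compound list
1 | (+)-sclareolide | C[C@@]12CC[C@H]3C(C)(C)CCC[C@]3(C)[C@H]1CC(=O)O2 | starting material
2 | potassium enolate of sclareolide | C[C@@]12CC[C@H]3C(C)(C)CCC[C@]3(C)[C@H]1C=C([O-])O2.[K+] | intermediate (not isolated)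
3 | 11-hydroxysclareolide (C11 epimers) | C[C@@]12CC[C@H]3C(C)(C)CCC[C@]3(C)[C@H]1C(O)C(=O)O2 | intermediate
4 | 13,14,15,16-tetranorlabdane-8α,11,12-triol (C11 epimers) | C[C@@]1(O)CC[C@H]2C(C)(C)CCC[C@]2(C)[C@H]1C(O)CO | intermediate
5 | 8α-hydroxydriman-11-al | C[C@@]1(O)CC[C@H]2C(C)(C)CCC[C@]2(C)[C@H]1C=O | intermediate
6 | (5S,10S)-drim-8-en-11-al | CC=1CC[C@H]2C(C)(C)CCC[C@]2(C)C=1C=O | intermediate
7 | ethynyl(trimethyl)silane | C#C[Si](C)(C)C | starting material
8 | lithium (trimethylsilyl)acetylide | [Li]C#C[Si](C)(C)C | intermediate (not isolated)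
9 | 11-[(trimethylsilyl)ethynyl]drim-8-en-11-ol (C11 epimers) | CC=1CC[C@H]2C(C)(C)CCC[C@]2(C)C=1C(O)C#C[Si](C)(C)C | intermediate
10 | 11-[(trimethylsilyl)ethynyl]drim-8-en-11-one | CC=1CC[C@H]2C(C)(C)CCC[C@]2(C)C=1C(=O)C#C[Si](C)(C)C | intermediate
11 | (11R)-11-[(trimethylsilyl)ethynyl]drim-8-en-11-ol | CC=1CC[C@H]2C(C)(C)CCC[C@]2(C)C=1[C@@H](O)C#C[Si](C)(C)C | intermediate (not isolated)
12 | (11S)-11-ethynyldrim-8-en-11-ol | CC=1CC[C@H]2C(C)(C)CCC[C@]2(C)C=1[C@@H](O)C#C | intermediate
13 | (11S)-11-ethynyl-11-(triethylsilyloxy)drim-8-ene (alkyne precursor of the key step) | CC=1CC[C@H]2C(C)(C)CCC[C@]2(C)C=1[C@@H](O[Si](CC)(CC)CC)C#C | intermediate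
14 | 3,3-diethoxyprop-1-yne | C#CC(OCC)OCC | starting material
15 | 2-(trimethylsilyl)ethanol | C[Si](C)(C)CCO | starting material
16 | (Z)-[2-(3,3-diethoxyprop-1-enyloxy)ethyl]trimethylsilane | C[Si](C)(C)CCO/C=C\C(OCC)OCC | intermediate
17 | chromium hexacarbonyl, Cr(CO)6 | O=C=[Cr](=C=O)(=C=O)(=C=O)(=C=O)=C=O | starting material
18 | (Z)-3,3-diethoxy-1-[2-(trimethylsilyl)ethoxy]prop-1-enyllithium | [Li]/C(OCC[Si](C)(C)C)=C/C(OCC)OCC | intermediate (not isolated)
19 | lithium acylpentacarbonylchromate, Li[(CO)5Cr=C(O)R] | [Li+].[O-]C(=[Cr](=C=O)(=C=O)(=C=O)(=C=O)=C=O)/C(OCC[Si](C)(C)C)=C/C(OCC)OCC | intermediate (not isolated)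
20 | tetramethylammonium acylpentacarbonylchromate, Me4N[(CO)5Cr=C(O)R] | C[N+](C)(C)C.[O-]C(=[Cr](=C=O)(=C=O)(=C=O)(=C=O)=C=O)/C(OCC[Si](C)(C)C)=C/C(OCC)OCC | intermediate
21 | acetoxycarbene complex, (CO)5Cr=C(OAc)R | CC(=O)OC(=[Cr](=C=O)(=C=O)(=C=O)(=C=O)=C=O)/C(OCC[Si](C)(C)C)=C/C(OCC)OCC | intermediate (not isolated)
22 | pentacarbonyl{(Z)-4,4-diethoxy-1,2-bis[2-(trimethylsilyl)ethoxy]but-2-en-1-ylidene}chromium (carbene precursor of the key step) | C[Si](C)(C)CCOC(=[Cr](=C=O)(=C=O)(=C=O)(=C=O)=C=O)/C(OCC[Si](C)(C)C)=C/C(OCC)OCC | intermediate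
23 | tricarbonyl(η6-arene)chromium complex of 24 (Cr(CO)3 on the new ring, written as a dot-joined pair) | CC=1CC[C@H]2C(C)(C)CCC[C@]2(C)C=1[C@@H](O[Si](CC)(CC)CC)c1cc(OCC[Si](C)(C)C)c(OCC[Si](C)(C)C)c(C(OCC)OCC)c1O.O=C=[Cr](=C=O)=C=O | intermediate (not isolated)
24 | (11R)-11-{5′-(diethoxymethyl)-6′-hydroxy-3′,4′-bis[2-(trimethylsilyl)ethoxy]phenyl}-11-(triethylsilyloxy)drim-8-ene (product of the key step) | CC=1CC[C@H]2C(C)(C)CCC[C@]2(C)C=1[C@@H](O[Si](CC)(CC)CC)c1cc(OCC[Si](C)(C)C)c(OCC[Si](C)(C)C)c(C(OCC)OCC)c1O | intermediate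
25 | 6′-O-(2,2,2-trichloroethoxysulfonyl) derivative of 24 | CC=1CC[C@H]2C(C)(C)CCC[C@]2(C)C=1[C@@H](O[Si](CC)(CC)CC)c1cc(OCC[Si](C)(C)C)c(OCC[Si](C)(C)C)c(C(OCC)OCC)c1OS(=O)(=O)OCC(Cl)(Cl)Cl | intermediate
26 | (11R)-C11 alcohol (11-aryl-drim-8-en-11-ol, aryl as in 25) | CC=1CC[C@H]2C(C)(C)CCC[C@]2(C)C=1[C@@H](O)c1cc(OCC[Si](C)(C)C)c(OCC[Si](C)(C)C)c(C(OCC)OCC)c1OS(=O)(=O)OCC(Cl)(Cl)Cl | intermediate
27 | (11S)-N-(11-aryl-drim-8-en-11-yl)-N′-isopropylidene-2-nitrobenzenesulfonohydrazide | CC=1CC[C@H]2C(C)(C)CCC[C@]2(C)C=1[C@H](N(N=C(C)C)S(=O)(=O)c1ccccc1[N+](=O)[O-])c1cc(OCC[Si](C)(C)C)c(OCC[Si](C)(C)C)c(C(OCC)OCC)c1OS(=O)(=O)OCC(Cl)(Cl)Cl | intermediate (not isolated)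
28 | (11S)-allylic monoalkyl diazene | CC=1CC[C@H]2C(C)(C)CCC[C@]2(C)C=1[C@H](N=N)c1cc(OCC[Si](C)(C)C)c(OCC[Si](C)(C)C)c(C(OCC)OCC)c1OS(=O)(=O)OCC(Cl)(Cl)Cl | intermediate (not isolated)
29 | (5S,8S,10S,E)-11-aryl-8-epi-drim-9(11)-ene, 6′-O-(2,2,2-trichloroethyl) sulfate, acetal and bis(silylethyl) ether intact | C[C@H]1CC[C@H]2C(C)(C)CCC[C@]2(C)/C1=C/c1cc(OCC[Si](C)(C)C)c(OCC[Si](C)(C)C)c(C(OCC)OCC)c1OS(=O)(=O)OCC(Cl)(Cl)Cl | intermediate
30 | ammonium 6′-sulfate of the acetal bis(silylethyl) ether | C[C@H]1CC[C@H]2C(C)(C)CCC[C@]2(C)/C1=C/c1cc(OCC[Si](C)(C)C)c(OCC[Si](C)(C)C)c(C(OCC)OCC)c1OS(=O)(=O)[O-].[NH4+] | intermediate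
31 | catechol diethyl acetal 6′-sulfate, tetrabutylammonium salt | C[C@H]1CC[C@H]2C(C)(C)CCC[C@]2(C)/C1=C/c1cc(O)c(O)c(C(OCC)OCC)c1OS(=O)(=O)[O-].CCCC[N+](CCCC)(CCCC)CCCC | intermediate (not isolated)
32 | CNP0149861.1, (5S,8S,10S,E)-configured aryl hydrogen sulfate | C[C@H]1CC[C@H]2C(C)(C)CCC[C@]2(C)/C1=C/c1cc(O)c(O)c(C=O)c1OS(=O)(=O)O | target

Total step count: 17. Longest linear sequence: 14 steps (steps 1–8 and 12–17, from 1).

Steps most likely to fail

Step 15. The displacement at the hindered, ionisable C11 carbinol may be slow or may lose its invertive course, 1,4-elimination of the oxyphosphonium may compete, and the diazene may react through the other rotamer (nitrogen on the β face, aryl toward C10), which would erode both the C8 configuration and the alkene geometry. The fallback sets out from 26 and comes back at 29. Acetic formic anhydride and pyridine (CH2Cl2, 0 °C) should give the C11 formate F1. Pd(OAc)2 (cat.) with n-Bu3P in THF at 23–40 °C then ionises the allylic formate with inversion, CO2 is lost, and the palladium hydride transfers hydrogen to the more substituted terminus C8 on the face anti to the departed oxygen (formate hydrogenolysis of an allylic ester with 1,3-transposition, a Tsuji–Trost-type process). This has the same stereochemical sense as step 15, so the same C11 epimer serves.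

Step 12. Alkyne insertion may be slow with the very hindered propargylic ether, and the β-acetal substituent on the carbene may slow electrocyclisation enough for the ketene stage to be diverted. The fallback brings the formyl carbon in after the ring is made. It sets out from 15 (with 17 and 13) and comes back at 25, and it also removes the reliance on the α-lithiation of 16 in step 10. Transfer vinylation of 15 with ethyl vinyl ether (Hg(OAc)2 cat., reflux) should give 2-(trimethylsilyl)ethyl vinyl ether F2. α-Lithiation (t-BuLi, THF, −78 → 0 °C), addition to 17 and exchange with Me4NBr should give the tetramethylammonium acylchromate F3. AcBr followed by 15, as in step 11, should give pentacarbonyl{1,2-bis[2-(trimethylsilyl)ethoxy]prop-2-en-1-ylidene}chromium F4. Benzannulation of F4 with 13 (THF, 50 °C; air) should give the C5′-unsubstituted phenol F5. Magnesium-mediated ortho-formylation (MgCl2, Et3N, paraformaldehyde, THF, reflux), for which C5′ is the only free position ortho to the C6′ hydroxyl, should give the salicylaldehyde F6. Sulfation as in step 13 should give the aldehyde trichloroethyl sulfate F7, and acetalisation (HC(OEt)3, EtOH, n-Bu4NBr3 cat., rt) returns to 25.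

Step 17. Cleavage of the second silylethyl ether may stall because the leaving group is then a catecholate, and the catecholate may be oxidised by air under basic fluoride. The fallback sets out from 29 and comes back at 32. BF3·OEt2 with 2,6-di-tert-butylpyridine as proton scavenger (CH2Cl2, −20 °C; aq. NaHCO3) cleaves both aryl silylethyl ethers by Lewis-acid-triggered β-silyl fragmentation and opens the acetal, which should give the catechol aldehyde trichloroethyl sulfate F8 while the sulfate is still a neutral diester. Zn and HCO2NH4 in MeOH should then give the ammonium salt of the target F9, and cold acidification to pH 2 with C18 desalting gives 32.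

Further compounds
F1 | step 15 | C11 formate of 26 | CC=1CC[C@H]2C(C)(C)CCC[C@]2(C)C=1[C@@H](OC=O)c1cc(OCC[Si](C)(C)C)c(OCC[Si](C)(C)C)c(C(OCC)OCC)c1OS(=O)(=O)OCC(Cl)(Cl)Cl
F2 | step 12 | 2-(trimethylsilyl)ethyl vinyl ether | C=COCC[Si](C)(C)C
F3 | step 12 | tetramethylammonium pentacarbonyl acylchromate from F2 | C[N+](C)(C)C.[O-]C(=[Cr](=C=O)(=C=O)(=C=O)(=C=O)=C=O)C(=C)OCC[Si](C)(C)C
F4 | step 12 | pentacarbonyl{1,2-bis[2-(trimethylsilyl)ethoxy]prop-2-en-1-ylidene}chromium | C[Si](C)(C)CCOC(=[Cr](=C=O)(=C=O)(=C=O)(=C=O)=C=O)C(=C)OCC[Si](C)(C)C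
F5 | step 12 | (11R)-11-{6′-hydroxy-3′,4′-bis[2-(trimethylsilyl)ethoxy]phenyl}-11-(triethylsilyloxy)drim-8-ene | CC=1CC[C@H]2C(C)(C)CCC[C@]2(C)C=1[C@@H](O[Si](CC)(CC)CC)c1cc(OCC[Si](C)(C)C)c(OCC[Si](C)(C)C)cc1O
F6 | step 12 | 5′-formyl derivative of F5 (salicylaldehyde) | CC=1CC[C@H]2C(C)(C)CCC[C@]2(C)C=1[C@@H](O[Si](CC)(CC)CC)c1cc(OCC[Si](C)(C)C)c(OCC[Si](C)(C)C)c(C=O)c1O
F7 | step 12 | 6′-O-(2,2,2-trichloroethoxysulfonyl) derivative of F6 | CC=1CC[C@H]2C(C)(C)CCC[C@]2(C)C=1[C@@H](O[Si](CC)(CC)CC)c1cc(OCC[Si](C)(C)C)c(OCC[Si](C)(C)C)c(C=O)c1OS(=O)(=O)OCC(Cl)(Cl)Cl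
F8 | step 17 | catechol aldehyde 6′-O-(2,2,2-trichloroethyl) sulfate | C[C@H]1CC[C@H]2C(C)(C)CCC[C@]2(C)/C1=C/c1cc(O)c(O)c(C=O)c1OS(=O)(=O)OCC(Cl)(Cl)Cl
F9 | step 17 | ammonium salt of the target | C[C@H]1CC[C@H]2C(C)(C)CCC[C@]2(C)/C1=C/c1cc(O)c(O)c(C=O)c1OS(=O)(=O)[O-].[NH4+]
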